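Ring C of the flavone (O1, C2, C3, C4, C4a, C8a) is dismantled into three pieces: a fully substituted ring A 2-iodophenol supplying O1, C8a and C4a, carbon monoxide as C4, and 4-ethynylanisole as C3–C2 carrying ring B. The feature exploited is the vinylogous ester O1–C2=C3–C4=O, which hangs on the ortho pair C8a/C4a of ring A. A single palladium-catalysed carbonylative annulation makes C4a–C4, C4–C3 and O1–C2 and closes the pyranone. The precursor bears benzyl ethers at the future O5 and O7, methyl at O6 and a MOM acetal at O8, so O8 alone can later be freed and acylated. The C3 methoxy group is added after ring closure.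

Key step: step 7

Assumption: 2,3-dihydroxy-4-methoxyacetophenone 1 is taken as a catalogue chemical. Acetophenone and phenol locants count from the carbon bearing acetyl or OH, and flavone locants are used from step 7 on. The target contains no stereocentre.

Step 1
Reactants: 1 2,3-dihydroxy-4-methoxyacetophenone
Product: 2 3-benzyloxy-2-hydroxy-4-methoxyacetophenone
Conditions: BnBr (1.05 equiv), K2CO3 (1.1 equiv), acetone, reflux
Reagents that add atoms: benzyl bromide, BrCc1ccccc1
Why: Williamson etherification under chelation control, in which the 2-OH is held by a strong hydrogen bond to the acetyl oxygen and stays inert to one equivalent of halide with a weak base, so the free 3-OH is alkylated.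

Step 2
Reactants: 2 3-benzyloxy-2-hydroxy-4-methoxyacetophenone
Product: 4 3-benzyloxy-2,5-dihydroxy-4-methoxyacetophenone, via potassium aryl sulfate 3 (not isolated)
Conditions: K2S2O8, aq KOH, pyridine, 10–20 °C; then aq HCl, 70 °C
Reagents that add atoms: potassium persulfate, [K+].[K+].[O-]S(=O)(=O)OOS(=O)(=O)[O-]
Why: Elbs persulfate oxidation, in which the phenolate attacks the peroxide oxygen through C5, the only open carbon conjugated with it because both ortho carbons are substituted, and short mild acid hydrolysis of sulfate ester 3 should free the hydroquinone while the benzyl ether persists.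

Step 3
Reactants: 4 3-benzyloxy-2,5-dihydroxy-4-methoxyacetophenone
Product: 5 3,5-bis(benzyloxy)-2-hydroxy-4-methoxyacetophenone
Conditions: BnBr (1.05 equiv), K2CO3 (1.1 equiv), acetone, reflux, argon
Reagents that add atoms: benzyl bromide, BrCc1ccccc1
Why: Williamson etherification again discriminates by hydrogen bonding, since the new 5-OH is an ordinary phenol whereas the 2-OH remains chelated to the ketone.

Step 4
Reactants: 5 3,5-bis(benzyloxy)-2-hydroxy-4-methoxyacetophenone
Product: 6 3,5-bis(benzyloxy)-4-methoxy-2-(methoxymethoxy)acetophenone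
Conditions: NaH (1.1 equiv), MOMCl, DMF, 0 °C to rt
Reagents that add atoms: chloromethyl methyl ether, COCCl
Why: Complete deprotonation with NaH breaks the chelate and the sodium phenolate is alkylated by MOMCl (Williamson-type acetal formation), which marks the future O8 as the only acid-labile oxygen.

Step 5
Reactants: 6 3,5-bis(benzyloxy)-4-methoxy-2-(methoxymethoxy)acetophenone
Product: 8 3,5-bis(benzyloxy)-4-methoxy-2-(methoxymethoxy)phenol, via aryl acetate 7 (not isolated)
Conditions: mCPBA (1.3 equiv), CH2Cl2, rt; aqueous wash, then K2CO3 (cat.), MeOH, rt, argon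
Reagents that add atoms: 3-chloroperbenzoic acid (mCPBA), O=C(OO)c1cccc(Cl)c1
Why: Baeyer–Villiger oxidation, in which the aryl group, pushed by its ortho and para alkoxy donors, migrates from the Criegee adduct in preference to methyl, and carbonate-catalysed transesterification of 7 in methanol then frees the future O1 without touching MOM or benzyl ethers.

Step 6
Reactants: 8 3,5-bis(benzyloxy)-4-methoxy-2-(methoxymethoxy)phenol
Product: 9 3,5-bis(benzyloxy)-2-iodo-4-methoxy-6-(methoxymethoxy)phenol
Conditions: NIS (1.0 equiv), MeCN, 0 °C, dark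
Reagents that add atoms: N-iodosuccinimide, O=C1CCC(=O)N1I
Why: Electrophilic aromatic iodination at the single ring C–H, which is ortho to the free hydroxyl and ortho and para to the two benzyloxy groups, so acid-free NIS should suffice and the MOM acetal is not endangered.

Step 7
Reactants: 9 3,5-bis(benzyloxy)-2-iodo-4-methoxy-6-(methoxymethoxy)phenol, 10 4-ethynylanisole (1.5 equiv), 11 carbon monoxide
Product: 14 5,7-bis(benzyloxy)-6,4'-dimethoxy-8-(methoxymethoxy)flavone, via hydroxyaryl ynone 12 (not isolated), via diethylamino enaminone 13 (not isolated)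
Conditions: PdCl2(dppf) (5 mol %), CO (20 bar), Et2NH, 120 °C, autoclave
Reagents that add atoms: diethylamine, CCNCC (its atoms sit only in 13 and leave again on ring closure)
Why: Zerovalent palladium, generated in situ from PdCl2(dppf), inserts into the C–I bond of 9, CO inserts to give an aroylpalladium iodide, and the acetylide formed from 10 and the amine replaces iodide so that reductive elimination releases ynone 12 with the C4a–C4 and C4–C3 bonds in place. Diethylamine then adds in conjugate fashion to 12 to give push–pull enaminone 13, whose amine-bearing carbon is attacked by the adjacent phenol oxygen with loss of the amine, an addition–elimination that closes ring C in the 6-endo mode and makes O1–C2. The closest known reaction type is exactly this one, the carbonylative Sonogashira coupling of 2-iodophenols with terminal alkynes followed by in situ cyclisation to flavones. Two selectivities are needed: CO insertion must precede alkynyl transfer, which CO pressure and the absence of copper favour, and closure must be 6-endo rather than 5-exo (aurone), which the enaminone secures because only its β-carbon remains electrophilic. Site selectivity on ring A is built into 9, since iodine sits on the only carbon that ever carried hydrogen and the single free hydroxyl is its ortho neighbour. No stereocentre is created.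

Step 8
Reactants: 14 5,7-bis(benzyloxy)-6,4'-dimethoxy-8-(methoxymethoxy)flavone
Product: 17 5,7-bis(benzyloxy)-3-hydroxy-6,4'-dimethoxy-8-(methoxymethoxy)flavone, via 3-lithioflavone 15 (not isolated), via dimethyl flavon-3-ylboronate 16 (not isolated)
Conditions: LiN(i-Pr)2 (1.5 equiv), THF, −78 °C; B(OMe)3, −78 to 0 °C; AcOH, 30% H2O2, 0 °C to rt
Reagents that add atoms: hydrogen peroxide, OO; trimethyl borate, COB(OC)OC (boron and methoxy groups sit only in 16); lithium diisopropylamide, [Li]N(C(C)C)C(C)C (lithium sits only in 15)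
Why: C3 lithiation of a flavone, borate trapping and peroxide oxidation (boron-to-oxygen 1,2-shift), which should work because H3 is the most acidic C–H, the lithium is held by the C4 carbonyl oxygen, ring A has no C–H left to compete and the C–B to C–O exchange is regiospecific.

Step 9
Reactants: 17 5,7-bis(benzyloxy)-3-hydroxy-6,4'-dimethoxy-8-(methoxymethoxy)flavone
Product: 18 5,7-bis(benzyloxy)-3,6,4'-trimethoxy-8-(methoxymethoxy)flavone
Conditions: MeI, K2CO3, acetone, reflux
Reagents that add atoms: iodomethane, CI
Why: Williamson methylation of the acidic enolic 3-OH, the only free hydroxyl in 17.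

Step 10
Reactants: 18 5,7-bis(benzyloxy)-3,6,4'-trimethoxy-8-(methoxymethoxy)flavone
Product: 19 5,7-bis(benzyloxy)-8-hydroxy-3,6,4'-trimethoxyflavone
Conditions: HCl (cat.), MeOH–THF, 45 °C
Reagents that add atoms: none
Why: Acid-catalysed acetal exchange removes the MOM group far faster than aryl benzyl or methyl ethers react, and partial loss of the acid-sensitive peri 5-O-benzyl group would be harmless because a chelated 5-OH does not compete in step 11 and is due to be freed in step 12.

Step 11
Reactants: 19 5,7-bis(benzyloxy)-8-hydroxy-3,6,4'-trimethoxyflavone, 20 isovaleryl chloride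
Product: 21 5,7-bis(benzyloxy)-3,6,4'-trimethoxyflavon-8-yl isovalerate
Conditions: Et3N, DMAP (cat.), CH2Cl2, 0 °C to rt
Reagents that add atoms: none
Why: DMAP-catalysed O-acylation (nucleophilic acyl substitution) of the only free hydroxyl places the isovalerate unambiguously on O8.

Step 12
Reactants: 21 5,7-bis(benzyloxy)-3,6,4'-trimethoxyflavon-8-yl isovalerate
Product: 22 5,7,8-trihydroxy-3,6,4'-trimethoxyflavone 8-isovalerate
Conditions: H2 (1 atm), 10% Pd/C, EtOAc, rt
Reagents that add atoms: none
Why: Heterogeneous catalytic hydrogenolysis of the two aryl benzyl ethers under neutral aprotic conditions leaves the ester, the methyl ethers and the tetrasubstituted C2=C3 bond intact and offers no base that could move the acyl group from O8 to O7.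

Compound list
1 | 2,3-dihydroxy-4-methoxyacetophenone | CC(=O)c1ccc(OC)c(O)c1O | starting material
2 | 3-benzyloxy-2-hydroxy-4-methoxyacetophenone | CC(=O)c1ccc(OC)c(OCc2ccccc2)c1O | intermediate
3 | potassium 5-acetyl-3-benzyloxy-4-hydroxy-2-methoxyphenyl sulfate | [K+].CC(=O)c1cc(OS(=O)(=O)[O-])c(OC)c(OCc2ccccc2)c1O | intermediate
4 | 3-benzyloxy-2,5-dihydroxy-4-methoxyacetophenone | CC(=O)c1cc(O)c(OC)c(OCc2ccccc2)c1O | intermediate
5 | 3,5-bis(benzyloxy)-2-hydroxy-4-methoxyacetophenone | CC(=O)c1cc(OCc2ccccc2)c(OC)c(OCc2ccccc2)c1O | intermediate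
6 | 3,5-bis(benzyloxy)-4-methoxy-2-(methoxymethoxy)acetophenone | CC(=O)c1cc(OCc2ccccc2)c(OC)c(OCc2ccccc2)c1OCOC | intermediate
7 | 3,5-bis(benzyloxy)-4-methoxy-2-(methoxymethoxy)phenyl acetate | CC(=O)Oc1cc(OCc2ccccc2)c(OC)c(OCc2ccccc2)c1OCOC | intermediate
8 | 3,5-bis(benzyloxy)-4-methoxy-2-(methoxymethoxy)phenol | Oc1cc(OCc2ccccc2)c(OC)c(OCc2ccccc2)c1OCOC | intermediate
9 | 3,5-bis(benzyloxy)-2-iodo-4-methoxy-6-(methoxymethoxy)phenol | Oc1c(I)c(OCc2ccccc2)c(OC)c(OCc2ccccc2)c1OCOC | intermediate
10 | 4-ethynylanisole | C#Cc1ccc(OC)cc1 | starting material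
11 | carbon monoxide | [C-]#[O+] | starting material
12 | 1-[2,4-bis(benzyloxy)-6-hydroxy-3-methoxy-5-(methoxymethoxy)phenyl]-3-(4-methoxyphenyl)prop-2-yn-1-one | COc1ccc(C#CC(=O)c2c(O)c(OCOC)c(OCc3ccccc3)c(OC)c2OCc3ccccc3)cc1 | intermediate
13 | (E)-1-[2,4-bis(benzyloxy)-6-hydroxy-3-methoxy-5-(methoxymethoxy)phenyl]-3-(diethylamino)-3-(4-methoxyphenyl)prop-2-en-1-one | CCN(CC)/C(=C/C(=O)c1c(O)c(OCOC)c(OCc2ccccc2)c(OC)c1OCc2ccccc2)c3ccc(OC)cc3 | intermediate
14 | 5,7-bis(benzyloxy)-6,4'-dimethoxy-8-(methoxymethoxy)flavone | COc1ccc(-c2cc(=O)c3c(OCc4ccccc4)c(OC)c(OCc4ccccc4)c(OCOC)c3o2)cc1 | intermediate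
15 | 3-lithio-5,7-bis(benzyloxy)-6,4'-dimethoxy-8-(methoxymethoxy)flavone | [Li]c1c(-c2ccc(OC)cc2)oc2c(OCOC)c(OCc3ccccc3)c(OC)c(OCc3ccccc3)c2c1=O | intermediate
16 | dimethyl [5,7-bis(benzyloxy)-6,4'-dimethoxy-8-(methoxymethoxy)flavon-3-yl]boronate | COB(OC)c1c(-c2ccc(OC)cc2)oc2c(OCOC)c(OCc3ccccc3)c(OC)c(OCc3ccccc3)c2c1=O | intermediate
17 | 5,7-bis(benzyloxy)-3-hydroxy-6,4'-dimethoxy-8-(methoxymethoxy)flavone | COc1ccc(-c2oc3c(OCOC)c(OCc4ccccc4)c(OC)c(OCc4ccccc4)c3c(=O)c2O)cc1 | intermediate
18 | 5,7-bis(benzyloxy)-3,6,4'-trimethoxy-8-(methoxymethoxy)flavone | COc1ccc(-c2oc3c(OCOC)c(OCc4ccccc4)c(OC)c(OCc4ccccc4)c3c(=O)c2OC)cc1 | intermediate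
19 | 5,7-bis(benzyloxy)-8-hydroxy-3,6,4'-trimethoxyflavone | COc1ccc(-c2oc3c(O)c(OCc4ccccc4)c(OC)c(OCc4ccccc4)c3c(=O)c2OC)cc1 | intermediate
20 | isovaleryl chloride | CC(C)CC(=O)Cl | starting material
21 | 5,7-bis(benzyloxy)-3,6,4'-trimethoxyflavon-8-yl isovalerate | COc1ccc(-c2oc3c(OC(=O)CC(C)C)c(OCc4ccccc4)c(OC)c(OCc4ccccc4)c3c(=O)c2OC)cc1 | intermediate
22 | 5,7,8-trihydroxy-3,6,4'-trimethoxyflavone 8-isovalerate | COc1ccc(-c2oc3c(OC(=O)CC(C)C)c(O)c(OC)c(O)c3c(=O)c2OC)cc1 | target

Total step count: 12. Longest linear sequence: 12 steps (1 to 22). Compounds 10, 11 and 20 are bought and enter directly.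

Steps most likely to fail

Risk 1, step 7. Oxidative addition into a C–I bond flanked by two oxygen substituents on a very electron-rich ring may be slow under CO. That leaves room for four competing processes:
- hydrodeiodination
- capture of the aroylpalladium species by diethylamine (aminocarbonylation)
- CO-free alkynylation
- intramolecular C–H arylation of the neighbouring benzyl ether

The fallback sets out from 9 and 10 and comes back at 14 through 12, which is now isolated. It uses neither palladium nor CO. Alkyne 10 is deprotonated with n-BuLi in THF at −78 °C to lithium (4-methoxyphenyl)acetylide F1. This is trapped with N-methoxy-N-methylcarbamoyl chloride to give N-methoxy-N-methyl-3-(4-methoxyphenyl)prop-2-ynamide F2. Iodophenol 9 is treated with two equivalents of n-BuLi at −78 °C, which causes O–H deprotonation and then iodine–lithium exchange, to give the dilithiated phenolate F3. F3 is acylated by F2 through a stable tetrahedral chelate and should give ynone 12 after an NH4Cl quench. Gentle warming of 12 with Et2NH in EtOH passes through 13 and closes ring C to 14.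

Risk 2, step 2. Conversion in the persulfate oxidation may be low. The electron-rich phenolate may be over-oxidised, and the benzyl ether may be partly lost during the acidic hydrolysis of the sulfate ester.

The fallback sets out from 2 and comes back at 6, replacing C–H oxidation by halogenation, borylation and oxidation:
- NBS in MeCN should brominate para to the chelated phenol and ortho to the methoxy group to give 3-benzyloxy-5-bromo-2-hydroxy-4-methoxyacetophenone F4.
- NaH and MOMCl give 3-benzyloxy-5-bromo-4-methoxy-2-(methoxymethoxy)acetophenone F5. Protection comes first so that no ortho-hydroxy ketone meets alkaline peroxide later.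
- Miyaura borylation (B2pin2, PdCl2(dppf), KOAc, dioxane, 90 °C) gives 3-benzyloxy-4-methoxy-2-(methoxymethoxy)-5-(4,4,5,5-tetramethyl-1,3,2-dioxaborolan-2-yl)acetophenone F6.
- H2O2 and NaOH at 0 °C give 3-benzyloxy-5-hydroxy-4-methoxy-2-(methoxymethoxy)acetophenone F7.
- BnBr with K2CO3 gives 6.

Risk 3, step 8. C3 deprotonation may be incomplete. Benzylic deprotonation of the benzyl ethers or addition of the amide base at C2 may compete, and borate capture of the hindered anion may be sluggish.

The fallback sets out from 14 and comes back at 17, and it uses an electrophilic oxidant instead of an anion. Dimethyldioxirane in acetone–CH2Cl2 at 0 °C should epoxidise the enol-ether C2=C3 bond to the racemic cis-fused 2,3-epoxide of 14 F8. On silica gel or with a trace of p-TsOH, F8 opens at C2–O and loses H3 to give flavonol 17.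

Further compounds
F1 | step 7 | lithium (4-methoxyphenyl)acetylide | [Li]C#Cc1ccc(OC)cc1
F2 | step 7 | N-methoxy-N-methyl-3-(4-methoxyphenyl)prop-2-ynamide | CON(C)C(=O)C#Cc1ccc(OC)cc1
F3 | step 7 | dilithiated phenolate, lithium 3,5-bis(benzyloxy)-2-lithio-4-methoxy-6-(methoxymethoxy)phenolate | [Li]Oc1c([Li])c(OCc2ccccc2)c(OC)c(OCc2ccccc2)c1OCOC
F4 | step 2 | 3-benzyloxy-5-bromo-2-hydroxy-4-methoxyacetophenone | CC(=O)c1cc(Br)c(OC)c(OCc2ccccc2)c1O
F5 | step 2 | 3-benzyloxy-5-bromo-4-methoxy-2-(methoxymethoxy)acetophenone | CC(=O)c1cc(Br)c(OC)c(OCc2ccccc2)c1OCOC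
F6 | step 2 | 3-benzyloxy-4-methoxy-2-(methoxymethoxy)-5-(4,4,5,5-tetramethyl-1,3,2-dioxaborolan-2-yl)acetophenone | CC(=O)c1cc(B2OC(C)(C)C(C)(C)O2)c(OC)c(OCc3ccccc3)c1OCOC
F7 | step 2 | 3-benzyloxy-5-hydroxy-4-methoxy-2-(methoxymethoxy)acetophenone | CC(=O)c1cc(O)c(OC)c(OCc2ccccc2)c1OCOC
F8 | step 8 | racemic cis-fused 2,3-epoxide of 14 (one enantiomer drawn) | COc1ccc([C@@]23O[C@@H]2C(=O)c4c(OCc5ccccc5)c(OC)c(OCc5ccccc5)c(OCOC)c4O3)cc1
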